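The ratio of J, the reagent, to L, the substrate, as charged is 2.00 in red and 4.18 in violet, while Z, the tris adduct, holds 3 J per L, so red lies below that need and violet above it.

| flask | L | J | remark | time |
|---|---|---|---|---|
| red | 0.023 M | 0.046 M | run made earlier |  |
| violet | 0.011 M | 0.046 M | run made earlier |  |
| birch | 0.023 M (fed, over 50 h) | 0.0460 M | all else is in the flask from the start; the feed brings no volume worth counting | 2.5 d |
| elm | 0.023 M | 0.0460 M (fed, over 5.0 h) | all else is in the flask from the start; the feed brings no volume worth counting | 2.5 d |
| oak | 0.023 M | 0.0460 M (fed, over 50 h) | all else is in the flask from the start; the feed brings no volume worth counting | 2.5 d |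
| larch | 0.023 M (in portions, 2, over 50 h) | 0.0460 M | first portion at the start, last at 50 h | 2.5 d |
| ash | 0.023 M | 0.0460 M | everything together at the start | 2.5 d |

- red (time / h: Z / %, X / %): 5.00: 30, 42; 12.0: 29, 32; 25.0: 21, 25; 40.0: 18, 20
- violet (time / h: Z / %, X / %): 2.50: 33, 46; 6.00: 59, 23; 12.0: 71, 7; 20.0: 77, 0

(readings scatter by 1.5 percentage points)



- the flask with the highest amount of Z, in percent of the L charged ("all alike" if they lie within 1.5 percentage points) (birch / elm / oak / larch / ash / all alike)
- final Z, as a percentage of the L charged, in birch
- final Z, as a percentage of the L charged, in elm
- final Z, as a percentage of the L charged, in oak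
- final Z, as a percentage of the L charged, in larch
- final Z, as a percentage of the L charged, in ash

Violet climbs to a reading of Z 77% as X, the mono adduct, falls to a reading of 0%. Red behaves differently: Z falls from 30% to 18%, and it falls with X, since Z over X reads 0.906, 0.840 and 0.900 at the last three readings.

So the late part of red can be reckoned through X. A loss of X proportional to the square of X integrates in closed form: the reciprocal of X grows in a straight line with time, at a slope s. The readings at 12.0 h and 40.0 h give s = 0.0670 /h, with X as a fraction of the L charged. That line gives 25.0% at 25.0 h, where the reading, not used for the slope, is 25%.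

From the X of 20% the reciprocal of s times X is 74.7 h. This is τ, the time in which X on that line falls to half of its value, the second-order half-life. X after a time t is then the present X divided by one plus t/τ.

Ash carries red's charges, so ash is red continued, and two times matter: τ and the 20.0 h left after the last reading, which is shorter. Their ratio is 0.268, so this reckoning puts ash at X 15.8% and, with Z following X, at Z 14.2%.

The forecast gives Z 43% in birch, 14% in elm, 19% in oak, 33% in larch and 14% in ash, names birch as highest, and says of the late fall: “This loss is a tentative reading”.

The flask gives Z 25.0% in birch, 15.8% in elm, 27.8% in oak, 30.0% in larch and 14.9% in ash, with larch highest; ash holds X 14.2%.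

    L + J → X (k = 24.4 /M/h)
    J + E ⇌ Z (K = 226 /M, k = 74.6 /M/h)
    L + X → G (k = 0.663 /M/h)
    J + X → E (k = 12.1 /M/h)

In larch, the first portion went through X to E, the bis adduct, and to Z, and just before the last addition, at 2.08 d, X stood at 0%, E at 11.7%, Z at 38.0% and J at 31.2% of its charge. After the last addition, L + J → X ran again, and at 2.50 d larch held X 24.2%, E 34.9%, Z 30.0% and J 7.68% of its charge. From that X, τ shortens to 61.8 h, so 180 h later X is reckoned at 6.19%; larch read at 10 d holds X 5.63%.

The data were computed from invented constants; the scatter is artificial.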